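**Plan**

- Numbering: ring A = C1 (ketone), C2=C3, C4 (acetoxy carbon), C5, C6 (spiro); ring B = C6, C7, C8 (lactone carbonyl), O, C9; side chain = C10 to C15.
- Enabling feature: the ring B oxygen on C9 is allylic to the E C10=C11 alkene. Moving it to C11 and the alkene to C9=C10 gives a tertiary allylic ester in a seven-membered lactone (C6, C7, C8, O, C11, C10, C9); this relationship makes the key step possible.
- Cuts, in retrosynthetic order: C4 acetate and both silyl groups; C9–O (ring contraction); C9=C10 (ring-closing metathesis); C15–O (ene oxygenation); C6–C7 (alkylation of a ring A dienolate with (S)-linalyl bromoacetate, which brings C7, C8 and C10–C15 in one piece); C6–C9 (aldol condensation with acetaldehyde).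
- Forward order: ring A is desymmetrised and oxidised to the enone, C9 is attached, the chain is joined at C6, C15 is oxygenated, the seven-membered ring is closed, ring B arises by contraction, and desilylation with acetylation at C4 finishes.
- Stereochemistry: C4 from enantioselective deprotonation with a chiral lithium amide; C6 from alkylation anti to the C4 silyloxy group; C11 from (S)-linalool, passed on to C9 and to the E C10=C11 geometry in the ring contraction; E C13=C14 from the ene reaction.

Key step: step 11

Assumption: lithium (R,R)-bis(1-phenylethyl)amide is taken to give the (S) enol silane 3, as with other 4-substituted cyclohexanones; if the sense were opposite, the (S,S) amide would be used.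

Abbreviations: TBS = tert-butyldimethylsilyl, TES = triethylsilyl, TMS = trimethylsilyl.

**Route**

Step 1
Reactants: 1 4-hydroxycyclohexanone
Product: 2 4-(tert-butyldimethylsilyloxy)cyclohexanone
Conditions: TBSCl, imidazole, DMF, rt
Reagents that add atoms: tert-butyldimethylsilyl chloride, CC(C)(C)[Si](C)(C)Cl
Why: Imidazole-mediated silylation of a secondary alcohol (standard silyl ether formation) protects the hydroxyl for the strongly basic steps that follow and creates no stereocentre.

Step 2
Reactants: 2 4-(tert-butyldimethylsilyloxy)cyclohexanone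
Product: 3 (S)-4-(tert-butyldimethylsilyloxy)-1-(trimethylsilyloxy)cyclohex-1-ene
Conditions: (R,R)-bis(1-phenylethyl)amine, n-BuLi, THF, −78 °C; TMSCl, then 2, −100 °C
Reagents that add atoms: trimethylsilyl chloride, C[Si](C)(C)Cl
Why: Enantioselective deprotonation of a prochiral ketone by a C2-symmetric chiral lithium amide with in situ silyl trapping distinguishes the two enantiotopic α-methylene groups, so that C4 becomes a stereocentre of (S) configuration under reagent control.

Step 3
Reactants: 3 (S)-4-(tert-butyldimethylsilyloxy)-1-(trimethylsilyloxy)cyclohex-1-ene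
Product: 4 (S)-4-(tert-butyldimethylsilyloxy)cyclohex-2-en-1-one
Conditions: Pd(OAc)2 (1.05 equiv), MeCN, rt
Reagents that add atoms: none
Why: Saegusa–Ito oxidation (palladation of the enol silane at C2, then β-hydride elimination from C3) introduces the C2=C3 alkene only on the side marked by the enol ether and leaves C4 untouched.

Step 4
Reactants: 4 (S)-4-(tert-butyldimethylsilyloxy)cyclohex-2-en-1-one; 5 acetaldehyde
Product: 7 (4S)-4-(tert-butyldimethylsilyloxy)-6-(1-hydroxyethyl)cyclohex-2-en-1-one (diastereomer mixture at C6 and the carbinol carbon), via lithium enolate 6 (not isolated)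
Conditions: LiN(i-Pr)2 (LDA), THF, −78 °C; 5, −78 °C; AcOH quench
Reagents that add atoms: acetaldehyde 5, CC=O
Why: Kinetic deprotonation of the enone at C6 (the only α-carbon bearing hydrogen) and aldol addition of enolate 6 to acetaldehyde attach C9; the new centres at C6 and the carbinol carbon are not controlled because both are erased in step 5.

Step 5
Reactants: 7 (4S)-4-(tert-butyldimethylsilyloxy)-6-(1-hydroxyethyl)cyclohex-2-en-1-one
Product: 9 (4S,6E)-4-(tert-butyldimethylsilyloxy)-6-ethylidenecyclohex-2-en-1-one, via mesylate 8 (not isolated)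
Conditions: MsCl, Et3N, CH2Cl2, 0 °C; then DBU, 0 °C to rt
Reagents that add atoms: none
Why: Mesylation of the β-hydroxy ketone and base-induced E1cB elimination give the conjugated exocyclic alkene, the E geometry being the thermodynamically preferred one with the methyl group turned away from the carbonyl.

Step 6
Reactants: 10 (S)-linalool; 11 bromoacetyl bromide
Product: 12 (S)-3,7-dimethylocta-1,6-dien-3-yl 2-bromoacetate ((S)-linalyl bromoacetate)
Conditions: 11, N,N-dimethylaniline, CH2Cl2, 0 °C to rt
Reagents that add atoms: bromoacetyl bromide 11, BrCC(Br)=O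
Why: Ester formation from an acyl halide succeeds on the hindered tertiary allylic alcohol because the acyl bromide is very reactive, while the weak amine base scavenges HBr so that the tertiary allylic C–O bond does not ionise and the C11 stereocentre is untouched.

Step 7
Reactants: 9 (4S,6E)-4-(tert-butyldimethylsilyloxy)-6-ethylidenecyclohex-2-en-1-one; 12 (S)-linalyl bromoacetate
Product: 14 (S)-3,7-dimethylocta-1,6-dien-3-yl 2-[(1R,5S)-5-(tert-butyldimethylsilyloxy)-1-ethenyl-2-oxocyclohex-3-en-1-yl]acetate, via lithium dienolate 13 (not isolated)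
Conditions: LiN(i-Pr)2 (LDA), THF–DMPU, −78 °C (9 added to the base); then 12, −78 to −40 °C
Reagents that add atoms: (S)-linalyl bromoacetate 12, C=C[C@@](C)(OC(=O)CBr)CCC=C(C)C
Why: Deconjugative α-alkylation of an extended enolate: γ-deprotonation of the ethylidene methyl gives dienolate 13, which the α-bromo ester alkylates at C6 on the face opposite the C4 silyloxy group (as in the trans-selective C6 alkylations of 4-silyloxycyclohexenone enolates), setting the quaternary (R)-C6 centre with C7 trans to the C4 oxygen and leaving the former ethylidene as the C6 vinyl group.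

Step 8
Reactants: 14 linalyl ester with C4 OTBS
Product: 16 (3S,5E)-7-hydroxy-3,7-dimethylocta-1,5-dien-3-yl 2-[(1R,5S)-5-(tert-butyldimethylsilyloxy)-1-ethenyl-2-oxocyclohex-3-en-1-yl]acetate, via hydroperoxide 15 (not isolated)
Conditions: O2, tetraphenylporphyrin (cat.), visible light, CH2Cl2, 0 °C; then PPh3, 0 °C to rt
Reagents that add atoms: dioxygen, O=O
Why: Schenck ene reaction followed by phosphine reduction: singlet oxygen engages only the electron-rich trisubstituted C14=C15 alkene (enone and monosubstituted vinyl groups are inert), and abstraction of a C13 hydrogen places the oxygen on C15 and the new alkene at C13=C14 with E geometry, while the regioisomeric secondary allylic alcohol from abstraction at a C15 methyl is an expected co-product to be removed by chromatography.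

Step 9
Reactants: 16 tertiary allylic alcohol
Product: 17 (3S,5E)-3,7-dimethyl-7-(triethylsilyloxy)octa-1,5-dien-3-yl 2-[(1R,5S)-5-(tert-butyldimethylsilyloxy)-1-ethenyl-2-oxocyclohex-3-en-1-yl]acetate
Conditions: TESOTf, 2,6-lutidine, CH2Cl2, −78 °C
Reagents that add atoms: triethylsilyl trifluoromethanesulfonate, CC[Si](CC)(CC)OS(=O)(=O)C(F)(F)F
Why: Silylation of the tertiary allylic alcohol with a silyl triflate and 2,6-lutidine at low temperature (standard for hindered alcohols) masks a hydroxyl that could otherwise act as ligand or leaving group in the palladium step, and touches no stereocentre.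

Step 10
Reactants: 17 diene ester with C4 OTBS and C15 OTES
Product: 18 (4S,6R,10S)-4-(tert-butyldimethylsilyloxy)-10-methyl-10-[(2E)-4-methyl-4-(triethylsilyloxy)pent-2-en-1-yl]-9-oxaspiro[5.6]dodeca-2,11-diene-1,8-dione (seven-membered lactone; spiro atom = C6, ring carbon 10 = C11)
Conditions: second-generation Grubbs catalyst (H2IMes)(PCy3)Cl2Ru=CHPh (10 mol %), toluene, 80 °C, high dilution
Reagents that add atoms: none
Why: Ring-closing metathesis of the two vinyl groups on C6 and C11 forms the C9=C10 alkene, cis by ring constraint, in a seven-membered lactone, helped by the fully substituted allylic carbons on both sides (Thorpe–Ingold effect) and free of competition because the enone and the C13=C14 alkene could only close four-membered rings.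

Step 11
Reactants: 18 seven-membered allylic lactone
Product: 19 (1R,5R,9S)-9-(tert-butyldimethylsilyloxy)-1-[(1E,4E)-2,6-dimethyl-6-(triethylsilyloxy)hepta-1,4-dien-1-yl]-2-oxaspiro[4.5]dec-7-ene-3,6-dione (ring carbon 1 = C9, spiro atom = C6, ring carbon 9 = C4)
Conditions: PdCl2(MeCN)2 (10 mol %), THF, rt
Reagents that add atoms: none
Why: Coordination of divalent palladium to the ring alkene C9=C10 makes C9 electrophilic; the carbonyl oxygen on C8 attacks it from the face opposite the metal to give a palladated bridged 1,3-dioxan-2-ylium ion, which collapses by anti departure of palladium and the C11 oxygen, severing the seven-membered ring and creating the C10=C11 alkene. The closest known reaction type is the PdCl2(MeCN)2-catalysed [3,3] transposition of allylic esters by cyclisation-induced rearrangement, applied here to an allylic lactone so that the transposition contracts the ring. Ring B closes in a 5-exo-trig mode (oxygen onto C9, C10 outside the new ring), and the six-membered dioxanylium ring formed alongside is opened again in the same step. The new C9 stereocentre is controlled by the (S)-C11 centre: both carboxylate oxygens are held on one face of the C9–C10–C11 unit, so oxygen is transferred suprafacially and (R)-C9 results while C11 becomes planar. The step needs E geometry at C10=C11, one face at C9 and reaction at one alkene only; with spiro C6 fixing the two-carbon bridge, the chair-like dioxanylium ion that places the C12 chain equatorial and the C11 methyl axial delivers E and (R)-C9 in a single pathway, and neither the enone nor the C13=C14 alkene carries an ester oxygen able to add to a palladium-bound alkene. Thermodynamics favour the product, which trades a tertiary ester, a seven-membered lactone and a disubstituted alkene for a secondary ester, a five-membered lactone and a trisubstituted alkene.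

Step 12
Reactants: 19 bis-silyl ether of the ring-contracted lactone
Product: 20 (1R,5R,9S)-9-hydroxy-1-[(1E,4E)-6-hydroxy-2,6-dimethylhepta-1,4-dien-1-yl]-2-oxaspiro[4.5]dec-7-ene-3,6-dione
Conditions: HF·pyridine, pyridine, THF, 0 °C to rt
Reagents that add atoms: none
Why: Fluoride-induced cleavage of both silyl ethers (Si–F bond formation) in pyridine-buffered medium frees the C4 and C15 hydroxyls without opening the lactone, adding to the enone or ionising the tertiary allylic alcohol, and changes no stereocentre.

Step 13
Reactants: 20 diol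
Product: 21 (+)-miliusane XVII, (1R,5R,9S)-1-[(1E,4E)-6-hydroxy-2,6-dimethylhepta-1,4-dien-1-yl]-3,6-dioxo-2-oxaspiro[4.5]dec-7-en-9-yl acetate
Conditions: Ac2O, pyridine, CH2Cl2, 0 °C to rt
Reagents that add atoms: acetic anhydride, CC(=O)OC(C)=O
Why: Chemoselective acetylation: the secondary allylic C4 hydroxyl reacts with acetic anhydride and pyridine, whereas the tertiary C15 hydroxyl is too hindered to be acylated under these conditions, so the target results without protection of C15.

**Compound list**

1 | 4-hydroxycyclohexanone | OC1CCC(=O)CC1 | starting material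
2 | 4-(tert-butyldimethylsilyloxy)cyclohexanone | CC(C)(C)[Si](C)(C)OC1CCC(=O)CC1 | intermediate
3 | (S)-4-(tert-butyldimethylsilyloxy)-1-(trimethylsilyloxy)cyclohex-1-ene | CC(C)(C)[Si](C)(C)O[C@@H]1CC=C(O[Si](C)(C)C)CC1 | intermediate
4 | (S)-4-(tert-butyldimethylsilyloxy)cyclohex-2-en-1-one | CC(C)(C)[Si](C)(C)O[C@@H]1C=CC(=O)CC1 | intermediate
5 | acetaldehyde | CC=O | starting material
6 | lithium (S)-4-(tert-butyldimethylsilyloxy)cyclohexa-1,5-dien-1-olate (not isolated) | CC(C)(C)[Si](C)(C)O[C@@H]1C=CC([O-])=CC1.[Li+] | intermediate
7 | (4S)-4-(tert-butyldimethylsilyloxy)-6-(1-hydroxyethyl)cyclohex-2-en-1-one (diastereomer mixture) | CC(C)(C)[Si](C)(C)O[C@@H]1C=CC(=O)C(C(C)O)C1 | intermediate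
8 | 1-[(5S)-5-(tert-butyldimethylsilyloxy)-2-oxocyclohex-3-en-1-yl]ethyl methanesulfonate (diastereomer mixture, not isolated) | CC(C)(C)[Si](C)(C)O[C@@H]1C=CC(=O)C(C(C)OS(C)(=O)=O)C1 | intermediate
9 | (4S,6E)-4-(tert-butyldimethylsilyloxy)-6-ethylidenecyclohex-2-en-1-one | CC(C)(C)[Si](C)(C)O[C@@H]1C=CC(=O)/C(=C/C)C1 | intermediate
10 | (S)-linalool | C=C[C@@](C)(O)CCC=C(C)C | starting material
11 | bromoacetyl bromide | BrCC(Br)=O | starting material
12 | (S)-3,7-dimethylocta-1,6-dien-3-yl 2-bromoacetate | C=C[C@@](C)(OC(=O)CBr)CCC=C(C)C | intermediate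
13 | lithium (S)-4-(tert-butyldimethylsilyloxy)-2-ethenylcyclohexa-1,5-dien-1-olate (not isolated) | CC(C)(C)[Si](C)(C)O[C@@H]1C=CC([O-])=C(C=C)C1.[Li+] | intermediate
14 | (S)-3,7-dimethylocta-1,6-dien-3-yl 2-[(1R,5S)-5-(tert-butyldimethylsilyloxy)-1-ethenyl-2-oxocyclohex-3-en-1-yl]acetate | CC(C)(C)[Si](C)(C)O[C@@H]1C=CC(=O)[C@@](C=C)(CC(=O)O[C@](C)(C=C)CCC=C(C)C)C1 | intermediate
15 | (3S,5E)-7-hydroperoxy-3,7-dimethylocta-1,5-dien-3-yl 2-[(1R,5S)-5-(tert-butyldimethylsilyloxy)-1-ethenyl-2-oxocyclohex-3-en-1-yl]acetate (not isolated) | CC(C)(C)[Si](C)(C)O[C@@H]1C=CC(=O)[C@@](C=C)(CC(=O)O[C@](C)(C=C)C/C=C/C(C)(C)OO)C1 | intermediate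
16 | (3S,5E)-7-hydroxy-3,7-dimethylocta-1,5-dien-3-yl 2-[(1R,5S)-5-(tert-butyldimethylsilyloxy)-1-ethenyl-2-oxocyclohex-3-en-1-yl]acetate | CC(C)(C)[Si](C)(C)O[C@@H]1C=CC(=O)[C@@](C=C)(CC(=O)O[C@](C)(C=C)C/C=C/C(C)(C)O)C1 | intermediate
17 | (3S,5E)-3,7-dimethyl-7-(triethylsilyloxy)octa-1,5-dien-3-yl 2-[(1R,5S)-5-(tert-butyldimethylsilyloxy)-1-ethenyl-2-oxocyclohex-3-en-1-yl]acetate | CC(C)(C)[Si](C)(C)O[C@@H]1C=CC(=O)[C@@](C=C)(CC(=O)O[C@](C)(C=C)C/C=C/C(C)(C)O[Si](CC)(CC)CC)C1 | intermediate
18 | (4S,6R,10S)-4-(tert-butyldimethylsilyloxy)-10-methyl-10-[(2E)-4-methyl-4-(triethylsilyloxy)pent-2-en-1-yl]-9-oxaspiro[5.6]dodeca-2,11-diene-1,8-dione | CC(C)(C)[Si](C)(C)O[C@@H]1C=CC(=O)[C@@]2(CC(=O)O[C@@](C)(C/C=C/C(C)(C)O[Si](CC)(CC)CC)C=C2)C1 | intermediate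
19 | (1R,5R,9S)-9-(tert-butyldimethylsilyloxy)-1-[(1E,4E)-2,6-dimethyl-6-(triethylsilyloxy)hepta-1,4-dien-1-yl]-2-oxaspiro[4.5]dec-7-ene-3,6-dione | CC(C)(C)[Si](C)(C)O[C@@H]1C=CC(=O)[C@@]2(CC(=O)O[C@@H]2/C=C(\C)C/C=C/C(C)(C)O[Si](CC)(CC)CC)C1 | intermediate
20 | (1R,5R,9S)-9-hydroxy-1-[(1E,4E)-6-hydroxy-2,6-dimethylhepta-1,4-dien-1-yl]-2-oxaspiro[4.5]dec-7-ene-3,6-dione | O[C@@H]1C=CC(=O)[C@@]2(CC(=O)O[C@@H]2/C=C(\C)C/C=C/C(C)(C)O)C1 | intermediate
21 | (+)-miliusane XVII | CC(=O)O[C@@H]1C=CC(=O)[C@@]2(CC(=O)O[C@@H]2/C=C(\C)C/C=C/C(C)(C)O)C1 | target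

**Step count and risks**

Total: 13 steps. Longest linear sequence: 12 steps (1 to 21 through steps 1–5 and 7–13); step 6 prepares the side-chain ester 12 from 10.

Steps most likely to fail:

1. Step 11 (ring contraction). The bridged oxypalladation may be slow because both alkene carbons sit next to fully substituted centres. Acid-induced ionisation of the tertiary allylic C11–O bond could then compete and erode both the transfer of configuration to C9 and the E geometry. The fallback sets out from 18 and returns at 19, replacing alkene activation by ionisation and recombination. Zerovalent palladium (Pd(PPh3)4, THF, rt to 50 °C) should ionise the tertiary allylic carboxylate with inversion to an η3-allyl palladium carboxylate (Tsuji–Trost-type ionisation). The tethered carboxylate is expected to return at the less substituted terminus C9 with a second inversion, closing the five-membered lactone on the same face from which it left. No other allylic ester is present in 18, since C4 and C15 carry silyl ethers. This fallback makes no new compound, F0.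

2. Step 7 (alkylation with 12). Proton transfer from the acidic α-bromo ester to dienolate 13, or slow displacement at a bromoacetate carrying a bulky tertiary allylic ester, may consume 12 by self-condensation and return 9. The fallback sets out from 9 and returns at 14, separating the C–C bond formation from the installation of the linalyl ester. Dienolate 13 is alkylated with commercial tert-butyl bromoacetate, which can be used in excess, to give tert-butyl ester F1. The tert-butyl ester is cleaved with 85% aqueous H3PO4 in toluene, conditions under which a TBS ether should survive, to give carboxylic acid F2. Steglich esterification of F2 with (S)-linalool 10 (DCC, DMAP, CH2Cl2) then gives 14.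

3. Step 8 (ene oxygenation). Hydrogen abstraction from a C15 methyl competes with abstraction from C13, so a large share of an advanced intermediate may be diverted to the secondary allylic alcohol. The fallback sets out from 10 and returns at 17, creating the C15 oxygen regiospecifically on the side chain before it is joined to ring A.
   - (S)-Linalool 10 is acetylated (Ac2O, Et3N, DMAP) to (S)-linalyl acetate F3.
   - Buffered mCPBA (NaHCO3, CH2Cl2, 0 °C) epoxidises only the trisubstituted alkene to give epoxide F4.
   - Sodium phenylselenide (PhSeNa from PhSeSePh and NaBH4, EtOH) opens the epoxide at its secondary carbon to give hydroxy selenide F5.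
   - Oxidation with H2O2 and syn elimination of the selenoxide, which can only occur away from the fully substituted carbinol carbon, gives E allylic alcohol F6.
   - TESOTf and 2,6-lutidine give triethylsilyl ether F7; i-Bu2AlH at −78 °C removes the acetate to give tertiary alcohol F8; bromoacetyl bromide 11 with N,N-dimethylaniline gives bromoacetate F9.
   - Alkylation of dienolate 13 (from 9) with F9 under the conditions of step 7 gives 17 directly, so steps 7 to 9 are replaced.

**Further compounds**

F0 | step 11 | none | none
F1 | step 7 | tert-butyl 2-[(1R,5S)-5-(tert-butyldimethylsilyloxy)-1-ethenyl-2-oxocyclohex-3-en-1-yl]acetate | CC(C)(C)[Si](C)(C)O[C@@H]1C=CC(=O)[C@@](C=C)(CC(=O)OC(C)(C)C)C1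
F2 | step 7 | 2-[(1R,5S)-5-(tert-butyldimethylsilyloxy)-1-ethenyl-2-oxocyclohex-3-en-1-yl]acetic acid | CC(C)(C)[Si](C)(C)O[C@@H]1C=CC(=O)[C@@](C=C)(CC(=O)O)C1
F3 | step 8 | (S)-3,7-dimethylocta-1,6-dien-3-yl acetate | C=C[C@@](C)(OC(C)=O)CCC=C(C)C
F4 | step 8 | (3S)-6,7-epoxy-3,7-dimethyloct-1-en-3-yl acetate (epimers at C6) | C=C[C@@](C)(OC(C)=O)CCC1OC1(C)C
F5 | step 8 | (3S)-7-hydroxy-3,7-dimethyl-6-(phenylselanyl)oct-1-en-3-yl acetate (epimers at C6) | C=C[C@@](C)(OC(C)=O)CCC([Se]c1ccccc1)C(C)(C)O
F6 | step 8 | (3S,5E)-7-hydroxy-3,7-dimethylocta-1,5-dien-3-yl acetate | C=C[C@@](C)(OC(C)=O)C/C=C/C(C)(C)O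
F7 | step 8 | (3S,5E)-3,7-dimethyl-7-(triethylsilyloxy)octa-1,5-dien-3-yl acetate | C=C[C@@](C)(OC(C)=O)C/C=C/C(C)(C)O[Si](CC)(CC)CC
F8 | step 8 | (3S,5E)-3,7-dimethyl-7-(triethylsilyloxy)octa-1,5-dien-3-ol | C=C[C@@](C)(O)C/C=C/C(C)(C)O[Si](CC)(CC)CC
F9 | step 8 | (3S,5E)-3,7-dimethyl-7-(triethylsilyloxy)octa-1,5-dien-3-yl 2-bromoacetate | C=C[C@@](C)(OC(=O)CBr)C/C=C/C(C)(C)O[Si](CC)(CC)CC
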